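Abbreviations: geranyl = (2E)-3,7-dimethylocta-2,6-dien-1-yl; MOM = methoxymethyl. Unprimed locants (C2, C3, C3a, C4 to C7, C7a) refer to the 2,3-dihydrobenzofuran (rings C and D); locants of the other half are written "benzofuran C2" and so on (rings A and B).

## Analysis of the target

Compound 30 is a 2-arylbenzofuran. A benzofuran (benzo ring A, furan ring B) with a free hydroxyl at benzofuran C6 and a geranyl chain at benzofuran C7 is bonded through benzofuran C2 to C4 of a 2,3-dihydrobenzofuran (aromatic ring C, dihydrofuran ring D), which carries a hydroxyl at C6 and a 2-hydroxypropan-2-yl group at C2. The only stereocentre is C2 of ring D, of (S) configuration; it has no second centre to relate to, so its absolute configuration must come from an enantiopure building block or a stereospecific step. The sensitive groups are the two trisubstituted alkenes of the geranyl chain (the inner one sits ortho to a phenol and can close to a chroman under acid), the tertiary alcohol, and the electron-rich rings, which rule out late halogenation, strong oxidants and hydrogenation. The main difficulty is ring C: it is 1,2,3,5-tetrasubstituted with three contiguous substituents (benzofuranyl at C4, the C3 methylene at C3a, the ring D oxygen at C7a), so C3a is flanked on both sides and hard to reach by substitution of a preformed arene. A second difficulty is placing the geranyl chain on ring A between two oxygens. The strategy rests on ring C being a resorcinol: the oxygens at C6 and C7a are 1,3-related and the two carbon substituents sit on the adjacent carbons C3a and C4. That is the pattern left when a malonyl-type unit (C3a, C7a and a carboxyl that is lost) is joined to the four carbons of a methyl ynone (C4, C5, C6, C7); if the malonyl unit is an α-carbethoxy γ-lactone, its ring oxygen is the secondary oxygen needed for ring D and its C5 is the future stereocentre.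

## Retrosynthetic reasoning

30 to 29. The last operation only frees the benzofuran C6 phenol and the tertiary alcohol. Both are carried as MOM ethers in 29: on ring A the group directs the metalation that places the geranyl chain, and on the tertiary oxygen it is an acetal that cannot migrate to a neighbouring alkoxide in the basic steps.

29 to 28. The O1–C2 bond of ring D is cut. The forward reaction is an intramolecular etherification of the C7a phenol with the activated secondary alcohol under inversion, so the open-chain carbinol in 28 must be (R). This reduces ring D and its stereocentre to a simple side-chain alcohol. The protected tertiary oxygen leaves only the direct 5-exo displacement open; a free one could form an epoxide and return the opposite configuration.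

28 to 14 and 24. Ring C is cut at C3a–C4 and at C7–C7a. This is preferred over a cut of the biaryl bond or of the C3a–C3 bond because it avoids substitution at the doubly flanked C3a altogether: the position of every substituent follows from the connectivity of the two partners. The ynone 14 supplies C4 to C7 with the benzofuran already on C4. The lactone ester 24 supplies C3a, C7a, the side chain with the carbinol oxygen, and one extra carboxyl. The forward reaction has to add the carbanion of 24 to the alkyne, close the ring by C-acylation, and lose the extra carboxyl so that the ring aromatises.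

24 to 21 and 22. The lactone is cut at the C3–C4 bond and at the acyl–oxygen bond, which leads to diethyl malonate 22 and the terminal epoxide 21. The malonate attacks the unhindered epoxide carbon, so the stereocentre is not touched and the (R) configuration of 21 appears unchanged in 24.

21 to 15. The epoxide is traced through the diol 19, the acetonide 18 and the tertiary alcohol 17 to the glycerate acetonide 15. The two methyl groups come from a methyl organomagnesium reagent, and the stereocentre of 15 is never a reacting centre. The (R) descriptor holds from 15 to 28 because the priority order of the four substituents does not change.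

14 to 11 and 12. The bond between benzofuran C2 and the alkyne is cut. A Sonogashira coupling of the 2-iodide 11 with but-3-yn-2-ol 12, followed by oxidation of the propargylic alcohol 13, gives the ynone without an alkyne protecting group and without handling a terminal ynone.

11 to 1 and 5. The iodide 11 comes from 9 by lithiation at benzofuran C2. The geranyl chain of 9 is cut at the aryl–CH2 bond, back to geranyl bromide 5 and an aryl metal at benzofuran C7, the position between the MOM ether oxygen and the furan oxygen. Because benzofuran C2–H is the most acidic site, it is blocked by a silyl group (4, then 8) during that metalation and freed again afterwards. Compound 4 comes from benzofuran-6-ol 1 through its MOM ether 2.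

## Alternatives that were turned down

Alternative 1: Ring D is cut at C2–C3 and O1–C2, so that C2 arrives as a one-carbon ylide and ring C as an ortho-quinone methide whose methide carbon is C3. In the forward step a carbonate base releases the quinone methide from a 2-(sulfonylmethyl)phenol that already carries bromine at the future C4 and a silyloxy group at the future C6. The ammonium ylide formed from a bromoacetate ester and a cinchona-derived tertiary amine adds to the methide carbon, and the phenoxide displaces the amine. The product is A1, tert-butyl (2S)-4-bromo-6-(triisopropylsilyloxy)-2,3-dihydrobenzofuran-2-carboxylate. Double methyl addition to the ester and a Suzuki coupling of the bromide with a 2-borylated derivative of 9 would complete the skeleton.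
- For it: the route is convergent, ring D and the stereocentre are formed in one step, and the biaryl bond is made by a cross-coupling. On that last point it is stronger than the chosen route, because a Suzuki coupling is more dependable than an annulation.
- Against it: the quinone methide has an unsubstituted methide carbon, so it is short-lived and prone to oligomerise. The only new stereocentre is the ylide carbon; induction must come from the chiral ammonium group alone as it adds to a CH2 terminus, and the α-ammonium ester centre can epimerise before ring closure, so the enantiomeric purity of A1 is not secured by the mechanism. The arene precursor also has the same contiguous 1,2,3,5-pattern, so the ring C problem is moved into its preparation and not solved.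
- Comparison: the chosen strategy takes the stereocentre from 15 without a selectivity question and builds the contiguous pattern from acyclic partners; it pays with a less certain ring-forming step.

Alternative 2: Both carbon–carbon bonds at ring C (C4 to benzofuran C2, and C3a to C3) are cut at once, and ring C appears as an aryne between C3a and C4. In the forward step iodine–magnesium exchange on A3, 1-bromo-2-iodo-3,5-bis(triisopropylsilyloxy)benzene, and loss of magnesium halide give the 3-silyloxyaryne. The 2-magnesiated form of 9 adds at C4, away from the silyloxy group, and the new arylmagnesium at C3a opens epoxide 21 under copper catalysis to give A2, (2R)-1-{2-[7-geranyl-6-(methoxymethoxy)benzofuran-2-yl]-4,6-bis(triisopropylsilyloxy)phenyl}-3-(methoxymethoxy)-3-methylbutan-2-ol.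
- For it: it is a three-component union with two bonds formed in one flask, it uses the same epoxide and the same end-game, and the direction of addition has an inductive rationale. In step count and convergence it is stronger than the chosen route.
- Against it: the aryne is generated in the presence of the geranyl chain and the furan ring of the nucleophile, and ene reactions with trisubstituted alkenes and [4+2] additions to furans are typical aryne reactions. The Grignard of the aryne precursor competes as a nucleophile, and a bulky silyloxy group steers less strictly than a small alkoxy group. The intermediate arylmagnesium is flanked on both sides and must open an epoxide before it is protonated or adds to more aryne.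
- Comparison: three selective events have to succeed in one flask. The chosen strategy is longer but uses only closed-shell anionic steps that leave the geranyl chain alone, and it fixes the substitution pattern by connectivity and not by a regioselectivity.

Alternative 3: The benzofuran C2=C3 bond of ring B is cut and traced back to an aldehyde carbon (future C3) and an aryl ester carbonyl carbon (future C2) held together through the ring A phenol oxygen. The precursor is A5, 6-formyl-2-geranyl-3-(triisopropylsilyloxy)phenyl (2S)-2-[2-(triethylsilyloxy)propan-2-yl]-6-(triisopropylsilyloxy)-2,3-dihydrobenzofuran-4-carboxylate. In the forward step low-valent titanium, made by zinc reduction of a titanium chloride, couples the two carbonyl carbons and closes ring B to give A4, the tris-silyl ether of the target (triisopropylsilyl on both phenols, triethylsilyl on the tertiary alcohol).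
- For it: titanium-induced oxo–ester cyclisation to benzofurans is an established reaction class, the halves are joined by a plain esterification, and the all-silyl protection allows a fluoride end-game with no acid near the geranyl phenol. On that point it is stronger than the chosen route.
- Against it: the ring C/D acid, with its stereocentre and the contiguous pattern, still has to be made, so the central problem is untouched and the step count rises. The aldehyde half needs the geranyl chain between two oxygens as well. The oxophilic, Lewis-acidic reagent in a hot ether solvent must spare a tertiary silyl ether and an aryl ester that can be cleaved reductively, and intermolecular pinacol coupling of the aldehyde competes.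
- Comparison: the chosen strategy forms ring C and the bond to the benzofuran in the same step, at the cost of an acidic final deprotection.

Key step: step 13

Assumption: 24 is used as the mixture of its two C3 epimers, because C3 becomes an aromatic carbon of ring C; compounds 1, 5, 12, 15 and 22 are taken as purchasable.

## Route

Step 1
Reactants: 1 benzofuran-6-ol
Product: 2 6-(methoxymethoxy)benzofuran
Conditions: NaH, DMF, 0 °C; MOMCl, 0 °C to rt
Reagents that add atoms: chloromethyl methyl ether (MOMCl), COCCl
Why: Williamson-type O-alkylation of the sodium phenoxide; the MOM ether is stable to the organolithium and alkoxide steps and later directs the metalation of step 3.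

Step 2
Reactants: 2 6-(methoxymethoxy)benzofuran
Product: 4 trimethyl[6-(methoxymethoxy)benzofuran-2-yl]silane, via aryllithium 3 (not isolated)
Conditions: n-BuLi, THF, −78 °C; TMSCl, −78 °C to rt
Reagents that add atoms: chlorotrimethylsilane, C[Si](C)(C)Cl
Why: Benzofuran C2–H is the kinetically most acidic site and is lithiated first at low temperature; silylation blocks it so that the next metalation is steered by the MOM ether.

Step 3
Reactants: 4 trimethyl[6-(methoxymethoxy)benzofuran-2-yl]silane; 5 geranyl bromide
Product: 8 [7-geranyl-6-(methoxymethoxy)benzofuran-2-yl]trimethylsilane, via aryllithium 6 (not isolated), via arylcopper 7 (not isolated)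
Conditions: n-BuLi, TMEDA, THF, −78 to 0 °C; CuBr·SMe2, −78 °C; 5, −78 °C to rt
Reagents that add atoms: none
Why: Directed ortho-metalation should take place at benzofuran C7, the only position flanked by the MOM ether oxygen and the furan oxygen; transmetalation to copper should then give allylic substitution at the primary carbon of 5 with the (E) alkene kept.

Step 4
Reactants: 8 [7-geranyl-6-(methoxymethoxy)benzofuran-2-yl]trimethylsilane
Product: 9 7-geranyl-6-(methoxymethoxy)benzofuran
Conditions: TBAF·3H2O, THF, rt to 50 °C
Reagents that add atoms: none
Why: Fluoride-induced protodesilylation; the silicon on benzofuran C2 is activated because the departing carbanion is stabilised by the ring oxygen, while the MOM ether and the alkenes are inert to fluoride.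

Step 5
Reactants: 9 7-geranyl-6-(methoxymethoxy)benzofuran
Product: 11 7-geranyl-2-iodo-6-(methoxymethoxy)benzofuran, via aryllithium 10 (not isolated)
Conditions: n-BuLi, THF, −78 °C; I2, −78 °C; aq. Na2S2O3
Reagents that add atoms: iodine, II
Why: Lithiation at the freed benzofuran C2 and iodination of the aryllithium, which is much faster than any reaction of iodine with the alkenes at −78 °C; excess iodine is removed reductively on work-up.

Step 6
Reactants: 11 7-geranyl-2-iodo-6-(methoxymethoxy)benzofuran; 12 but-3-yn-2-ol
Product: 13 4-[7-geranyl-6-(methoxymethoxy)benzofuran-2-yl]but-3-yn-2-ol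
Conditions: PdCl2(PPh3)2 (3 mol %), CuI (5 mol %), Et3N, THF, rt
Reagents that add atoms: none
Why: Sonogashira coupling of a reactive heteroaryl iodide with a terminal alkyne; the free secondary alcohol is tolerated, and its configuration does not matter because it is oxidised next.

Step 7
Reactants: 13 4-[7-geranyl-6-(methoxymethoxy)benzofuran-2-yl]but-3-yn-2-ol
Product: 14 4-[7-geranyl-6-(methoxymethoxy)benzofuran-2-yl]but-3-yn-2-one
Conditions: MnO2, CH2Cl2, rt
Reagents that add atoms: none
Why: Activated MnO2 oxidises propargylic alcohols selectively and leaves the geranyl alkenes, the MOM ether and the benzofuran untouched.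

Step 8
Reactants: 15 methyl (4R)-2,2-dimethyl-1,3-dioxolane-4-carboxylate
Product: 17 2-[(4R)-2,2-dimethyl-1,3-dioxolan-4-yl]propan-2-ol, via ketone 16 (not isolated)
Conditions: MeMgBr (2.5 equiv), THF, 0 °C to rt; aq. NH4Cl
Reagents that add atoms: methylmagnesium bromide, C[Mg]Br
Why: Double Grignard addition to the ester through the methyl ketone; carbonyl addition outruns enolisation, so the α-alkoxy stereocentre of 15 should be carried over unchanged.

Step 9
Reactants: 17 2-[(4R)-2,2-dimethyl-1,3-dioxolan-4-yl]propan-2-ol
Product: 18 (4R)-4-[2-(methoxymethoxy)propan-2-yl]-2,2-dimethyl-1,3-dioxolane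
Conditions: MOMCl, iPr2NEt, Bu4NI (cat.), CH2Cl2, 40 °C
Reagents that add atoms: chloromethyl methyl ether (MOMCl), COCCl
Why: Acetal formation on the tertiary alcohol, with iodide catalysis to raise the reactivity of the alkylating agent; an acetal is chosen because a silyl group could migrate to the neighbouring alkoxide formed in steps 11 to 13.

Step 10
Reactants: 18 (4R)-4-[2-(methoxymethoxy)propan-2-yl]-2,2-dimethyl-1,3-dioxolane
Product: 19 (2R)-3-(methoxymethoxy)-3-methylbutane-1,2-diol
Conditions: AcOH–H2O (4:1), rt
Reagents that add atoms: none
Why: Selective ketal hydrolysis; the isopropylidene ketal ionises to a tertiary oxocarbenium ion far more readily than the formaldehyde acetal, so the MOM ether should survive the weak acid.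

Step 11
Reactants: 19 (2R)-3-(methoxymethoxy)-3-methylbutane-1,2-diol
Product: 21 (2R)-2-[2-(methoxymethoxy)propan-2-yl]oxirane, via hydroxy tosylate 20 (not isolated)
Conditions: TsCl, Et3N, Bu2SnO (2 mol %), CH2Cl2, 0 °C; then K2CO3, MeOH, rt
Reagents that add atoms: none
Why: Tin-catalysed sulfonylation is selective for the primary hydroxyl (the secondary one is also shielded by the adjacent quaternary carbon), and the secondary alkoxide then closes the epoxide in a 3-exo-tet Williamson reaction; the C–O bond at the stereocentre is never broken, so (R) is retained.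

Step 12
Reactants: 21 (2R)-2-[2-(methoxymethoxy)propan-2-yl]oxirane; 22 diethyl malonate
Product: 24 ethyl (5R)-5-[2-(methoxymethoxy)propan-2-yl]-2-oxooxolane-3-carboxylate, via hydroxy malonate 23 (not isolated)
Conditions: NaOEt, EtOH, rt to reflux; AcOH
Reagents that add atoms: none
Why: Classical malonate–epoxide lactone synthesis: the malonate anion opens the epoxide at the unhindered CH2 in an SN2 reaction and the alkoxide lactonises onto one ester; the stereocentre is not a reacting centre, and the C3 epimers are used together.

Step 13
Reactants: 14 4-[7-geranyl-6-(methoxymethoxy)benzofuran-2-yl]but-3-yn-2-one; 24 ethyl (5R)-5-[2-(methoxymethoxy)propan-2-yl]-2-oxooxolane-3-carboxylate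
Product: 28 (2R)-1-{2-[7-geranyl-6-(methoxymethoxy)benzofuran-2-yl]-4,6-dihydroxyphenyl}-3-(methoxymethoxy)-3-methylbutan-2-ol, via Michael adduct 25 (not isolated), via diketo ester 26 (not isolated), via diketo acid 27 (not isolated)
Conditions: NaOEt (2.2 equiv), EtOH–THF, 0 °C (slow addition of 14) to 60 °C; then 2 M aq. KOH, 70 °C; then AcOH to pH 5, 50 °C
Reagents that add atoms: none
Why: Proposed new method: the sodium enolate of 24, a tertiary malonate-type carbanion, should add to the alkyne carbon of 14 that bears the benzofuran (forming C3a–C4), and protonation of the allenolate gives enone 25, in which anti addition places the acetyl group cis to the new quaternary carbon. Ethoxide then forms the extended enolate of the methyl ketone, whose terminal carbon acylates at the lactone carbonyl (forming C7–C7a) in a 6-exo-trig Claisen closure that closes ring C, opens the lactone and frees the secondary alkoxide; the product 26 is held as its 1,3-diketone enolate, which makes the closure irreversible. Hydroxide then cleaves the ester on the quaternary carbon, and on acidification the β-keto acid 27 loses CO2 and tautomerises to the resorcinol 28; attack at the ethyl ester in place of the lactone carbonyl would converge on the same acid after hydrolysis. The closest known reaction type is the Michael–Claisen synthesis of cyclohexane-1,3-diones from malonates and enones, together with the condensation of acetonedicarboxylates with ynones to resorcylates; what is new is the α-carbethoxy lactone as a tertiary donor in combination with an ynone. No stereocentre is created: the quaternary carbon of 25 to 27 becomes aromatic, and the (R) carbinol is preserved because the lactone opens at the acyl–oxygen bond. The step needs C-acylation to win over O-acylation and needs the alkene geometry that can cyclise; the quaternary donor carbon secures the first, because an O-acylated enol lactone cannot become an aromatic 2-pyranone and so reverts, and reversible ethoxide addition to the enone secures the second by equilibrating the geometrical isomers. Ethoxide that adds to 14 first is not lost, because the β-ethoxy enone is converted to 25 by addition–elimination.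

Step 14
Reactants: 28 (2R)-1-{2-[7-geranyl-6-(methoxymethoxy)benzofuran-2-yl]-4,6-dihydroxyphenyl}-3-(methoxymethoxy)-3-methylbutan-2-ol
Product: 29 (2S)-4-[7-geranyl-6-(methoxymethoxy)benzofuran-2-yl]-2-[2-(methoxymethoxy)propan-2-yl]-2,3-dihydrobenzofuran-6-ol
Conditions: PPh3, DIAD, THF, 0 °C to rt
Reagents that add atoms: none
Why: Intramolecular Mitsunobu etherification: the C7a phenol displaces the alkoxyphosphonium group in a 5-exo-tet closure with inversion, turning the (R) carbinol into (S) at C2; the other phenol is para to the chain and cannot reach, and the protected tertiary oxygen cannot form an epoxide that would lead to retention.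

Step 15
Reactants: 29 (2S)-4-[7-geranyl-6-(methoxymethoxy)benzofuran-2-yl]-2-[2-(methoxymethoxy)propan-2-yl]-2,3-dihydrobenzofuran-6-ol
Product: 30 (2S)-4-(7-geranyl-6-hydroxybenzofuran-2-yl)-2-(2-hydroxypropan-2-yl)-2,3-dihydrobenzofuran-6-ol
Conditions: 3 M aq. HCl, MeOH–THF, 40 °C
Reagents that add atoms: none
Why: Acid-catalysed transacetalisation of both MOM ethers to dimethoxymethane; cleavage occurs at the acetal carbon and not at C2 or the tertiary carbon, so the stereocentre is untouched, and dilute acid at mild temperature is chosen to keep the geranyl alkenes from being protonated.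

## Compound list

1 | benzofuran-6-ol | Oc1ccc2ccoc2c1 | starting material
2 | 6-(methoxymethoxy)benzofuran | COCOc1ccc2ccoc2c1 | intermediate
3 | [6-(methoxymethoxy)benzofuran-2-yl]lithium | COCOc1ccc2cc([Li])oc2c1 | intermediate (not isolated)
4 | trimethyl[6-(methoxymethoxy)benzofuran-2-yl]silane | COCOc1ccc2cc([Si](C)(C)C)oc2c1 | intermediate
5 | geranyl bromide, (2E)-1-bromo-3,7-dimethylocta-2,6-diene | CC(C)=CCC/C(C)=C/CBr | starting material
6 | [6-(methoxymethoxy)-2-(trimethylsilyl)benzofuran-7-yl]lithium | COCOc1ccc2cc([Si](C)(C)C)oc2c1[Li] | intermediate (not isolated)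
7 | [6-(methoxymethoxy)-2-(trimethylsilyl)benzofuran-7-yl]copper | COCOc1ccc2cc([Si](C)(C)C)oc2c1[Cu] | intermediate (not isolated)
8 | [7-geranyl-6-(methoxymethoxy)benzofuran-2-yl]trimethylsilane | COCOc1ccc2cc([Si](C)(C)C)oc2c1C/C=C(\C)CCC=C(C)C | intermediate
9 | 7-geranyl-6-(methoxymethoxy)benzofuran | COCOc1ccc2ccoc2c1C/C=C(\C)CCC=C(C)C | intermediate
10 | [7-geranyl-6-(methoxymethoxy)benzofuran-2-yl]lithium | COCOc1ccc2cc([Li])oc2c1C/C=C(\C)CCC=C(C)C | intermediate (not isolated)
11 | 7-geranyl-2-iodo-6-(methoxymethoxy)benzofuran | COCOc1ccc2cc(I)oc2c1C/C=C(\C)CCC=C(C)C | intermediate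
12 | but-3-yn-2-ol (racemic) | CC(O)C#C | starting material
13 | 4-[7-geranyl-6-(methoxymethoxy)benzofuran-2-yl]but-3-yn-2-ol (racemic at the carbinol) | CC(O)C#Cc1cc2ccc(OCOC)c(C/C=C(\C)CCC=C(C)C)c2o1 | intermediate
14 | 4-[7-geranyl-6-(methoxymethoxy)benzofuran-2-yl]but-3-yn-2-one | CC(=O)C#Cc1cc2ccc(OCOC)c(C/C=C(\C)CCC=C(C)C)c2o1 | intermediate
15 | methyl (4R)-2,2-dimethyl-1,3-dioxolane-4-carboxylate (methyl (R)-glycerate acetonide) | COC(=O)[C@H]1COC(C)(C)O1 | starting material
16 | 1-[(4R)-2,2-dimethyl-1,3-dioxolan-4-yl]ethan-1-one | CC(=O)[C@H]1COC(C)(C)O1 | intermediate (not isolated)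
17 | 2-[(4R)-2,2-dimethyl-1,3-dioxolan-4-yl]propan-2-ol | CC(C)(O)[C@H]1COC(C)(C)O1 | intermediate
18 | (4R)-4-[2-(methoxymethoxy)propan-2-yl]-2,2-dimethyl-1,3-dioxolane | COCOC(C)(C)[C@H]1COC(C)(C)O1 | intermediate
19 | (2R)-3-(methoxymethoxy)-3-methylbutane-1,2-diol | COCOC(C)(C)[C@H](O)CO | intermediate
20 | (2R)-2-hydroxy-3-(methoxymethoxy)-3-methylbutyl 4-methylbenzenesulfonate | COCOC(C)(C)[C@H](O)COS(=O)(=O)c1ccc(C)cc1 | intermediate (not isolated)
21 | (2R)-2-[2-(methoxymethoxy)propan-2-yl]oxirane | COCOC(C)(C)[C@H]1CO1 | intermediate
22 | diethyl malonate | CCOC(=O)CC(=O)OCC | starting material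
23 | diethyl 2-[(2R)-2-hydroxy-3-(methoxymethoxy)-3-methylbutyl]propanedioate (formed as its sodium alkoxide) | CCOC(=O)C(C[C@@H](O)C(C)(C)OCOC)C(=O)OCC | intermediate (not isolated)
24 | ethyl (5R)-5-[2-(methoxymethoxy)propan-2-yl]-2-oxooxolane-3-carboxylate (both C3 epimers) | CCOC(=O)C1C[C@H](C(C)(C)OCOC)OC1=O | intermediate
25 | ethyl (5R)-3-{(1E)-1-[7-geranyl-6-(methoxymethoxy)benzofuran-2-yl]-3-oxobut-1-en-1-yl}-5-[2-(methoxymethoxy)propan-2-yl]-2-oxooxolane-3-carboxylate (both C3 epimers) | CCOC(=O)C1(C[C@H](C(C)(C)OCOC)OC1=O)/C(=C\C(C)=O)c1cc2ccc(OCOC)c(C/C=C(\C)CCC=C(C)C)c2o1 | intermediate (not isolated)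
26 | ethyl 2-[7-geranyl-6-(methoxymethoxy)benzofuran-2-yl]-1-[(2R)-2-hydroxy-3-(methoxymethoxy)-3-methylbutyl]-4,6-dioxocyclohex-2-ene-1-carboxylate (both C1 epimers, formed as its enolate) | CCOC(=O)C1(C[C@@H](O)C(C)(C)OCOC)C(=O)CC(=O)C=C1c1cc2ccc(OCOC)c(C/C=C(\C)CCC=C(C)C)c2o1 | intermediate (not isolated)
27 | 2-[7-geranyl-6-(methoxymethoxy)benzofuran-2-yl]-1-[(2R)-2-hydroxy-3-(methoxymethoxy)-3-methylbutyl]-4,6-dioxocyclohex-2-ene-1-carboxylic acid (both C1 epimers) | OC(=O)C1(C[C@@H](O)C(C)(C)OCOC)C(=O)CC(=O)C=C1c1cc2ccc(OCOC)c(C/C=C(\C)CCC=C(C)C)c2o1 | intermediate (not isolated)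
28 | (2R)-1-{2-[7-geranyl-6-(methoxymethoxy)benzofuran-2-yl]-4,6-dihydroxyphenyl}-3-(methoxymethoxy)-3-methylbutan-2-ol | CC(C)=CCC/C(C)=C/Cc1c(OCOC)ccc2cc(-c3cc(O)cc(O)c3C[C@H](C(C)(C)OCOC)O)oc12 | intermediate
29 | (2S)-4-[7-geranyl-6-(methoxymethoxy)benzofuran-2-yl]-2-[2-(methoxymethoxy)propan-2-yl]-2,3-dihydrobenzofuran-6-ol | CC(C)=CCC/C(C)=C/Cc1c(OCOC)ccc2cc(-c3cc(O)cc4c3C[C@@H](C(C)(C)OCOC)O4)oc12 | intermediate
30 | (2S)-4-(7-geranyl-6-hydroxybenzofuran-2-yl)-2-(2-hydroxypropan-2-yl)-2,3-dihydrobenzofuran-6-ol (CNP0312668.2) | CC(C)=CCC/C(C)=C/Cc1c(O)ccc2cc(-c3cc(O)cc4c3C[C@@H](C(C)(C)O)O4)oc12 | target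

## Step count and least certain steps

Total step count: 15. Longest linear sequence: 10 steps (steps 1 to 7, then 13, 14 and 15); the lactone branch (steps 8 to 12) joins at step 13.

**Step 13 (key step, proposed new method).**
- What may go wrong: the hindered tertiary carbanion may add to the ynone too slowly, so that self-condensation of the enolisable ynone takes over. The sequence may also stall at the Michael adduct, or close through oxygen, if the Claisen ring closure onto the carbonyl at the quaternary carbon is slower than expected.
- Fallback (known reactions only), from 9 and 21 back to 28: ring C is taken from a purchased arene and the two carbon–carbon bonds are made one after the other.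
  - 5-Bromobenzene-1,3-diol F1 would be silylated (TIPSCl, imidazole, DMF) to 1-bromo-3,5-bis(triisopropylsilyloxy)benzene F2.
  - F2 would be iodinated (NIS, cat. TFA, MeCN) para to one silyloxy group, at the position next to bromine, to give 1-bromo-2-iodo-3,5-bis(triisopropylsilyloxy)benzene F3 (identical with A3). The position between the two silyloxy groups is shielded.
  - Selective iodine–magnesium exchange on F3 (iPrMgCl·LiCl, THF, −40 °C, kept cold so that no aryne forms) and CuI-catalysed opening of epoxide 21 at its CH2 would give (2R)-1-[2-bromo-4,6-bis(triisopropylsilyloxy)phenyl]-3-(methoxymethoxy)-3-methylbutan-2-ol F4.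
  - Compound 9 would be lithiated at benzofuran C2 and borylated with 2-isopropoxy-4,4,5,5-tetramethyl-1,3,2-dioxaborolane to 2-[7-geranyl-6-(methoxymethoxy)benzofuran-2-yl]-4,4,5,5-tetramethyl-1,3,2-dioxaborolane F5.
  - Suzuki coupling of F4 with F5 (Pd(OAc)2, SPhos, K3PO4, toluene–water, 80 °C) would give (2R)-1-{2-[7-geranyl-6-(methoxymethoxy)benzofuran-2-yl]-4,6-bis(triisopropylsilyloxy)phenyl}-3-(methoxymethoxy)-3-methylbutan-2-ol F6 (identical with A2).
  - TBAF in THF would free the two phenols and return the route to 28.

**Step 3.**
- What may go wrong: incomplete or misdirected metalation, or allylic transposition and loss of alkene geometry in the copper-mediated coupling with the allylic bromide.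
- Fallback, from 4 back to 8: the aryllithium formed as in step 3 would be trapped with 2-isopropoxy-4,4,5,5-tetramethyl-1,3,2-dioxaborolane to give 2-[6-(methoxymethoxy)-2-(trimethylsilyl)benzofuran-7-yl]-4,4,5,5-tetramethyl-1,3,2-dioxaborolane F7. This boronate can be purified, so the site of metalation can be checked. A palladium-catalysed Suzuki–Miyaura allylation of F7 with 5 (Pd(PPh3)4, K2CO3, THF–water, 50 °C) would then deliver the aryl group to the unsubstituted end of the allyl–palladium intermediate and give 8.

**Step 14.**
- What may go wrong: activation of the carbinol, which sits next to a fully substituted carbon, may be slow, and elimination towards the benzylic position or intermolecular alkylation of the second phenol may compete with the ring closure.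
- Fallback, from 28 back to 29: both phenols would be silylated (TBSCl, imidazole, DMF; the hindered carbinol stays free) to (2R)-1-{2,4-bis[(tert-butyldimethylsilyl)oxy]-6-[7-geranyl-6-(methoxymethoxy)benzofuran-2-yl]phenyl}-3-(methoxymethoxy)-3-methylbutan-2-ol F8. The carbinol would be converted (MsCl, Et3N, CH2Cl2, 0 °C) to (2R)-1-{2,4-bis[(tert-butyldimethylsilyl)oxy]-6-[7-geranyl-6-(methoxymethoxy)benzofuran-2-yl]phenyl}-3-(methoxymethoxy)-3-methylbutan-2-yl methanesulfonate F9. TBAF in THF would then release the phenoxides, and the ortho phenoxide would displace the sulfonate with inversion (intramolecular Williamson reaction, 5-exo-tet) to give 29.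

**Step 15.**
- What may go wrong: acid-induced cyclisation of the geranyl chain onto the freed ortho phenol (chroman formation), or incomplete cleavage of the tertiary alkyl MOM ether under acid mild enough to spare the alkenes.
- Fallback, from 29 back to 30: the one free phenol would be acetylated (Ac2O, pyridine) to (2S)-4-[7-geranyl-6-(methoxymethoxy)benzofuran-2-yl]-2-[2-(methoxymethoxy)propan-2-yl]-2,3-dihydrobenzofuran-6-yl acetate F10, so that no protic group is left. Both MOM ethers would be cleaved without protic acid by Me2BBr (CH2Cl2, −78 °C), which turns them into bromomethyl ethers that hydrolyse on work-up with aq. NaHCO3, to give (2S)-4-(7-geranyl-6-hydroxybenzofuran-2-yl)-2-(2-hydroxypropan-2-yl)-2,3-dihydrobenzofuran-6-yl acetate F11. Here the phenol is liberated only under basic conditions. Methanolysis of the acetate (K2CO3, MeOH, rt) would give 30.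

Further compounds

F1 | step 13 | 5-bromobenzene-1,3-diol | Oc1cc(O)cc(Br)c1
F2 | step 13 | 1-bromo-3,5-bis(triisopropylsilyloxy)benzene | CC(C)[Si](Oc1cc(Br)cc(O[Si](C(C)C)(C(C)C)C(C)C)c1)(C(C)C)C(C)C
F3 | step 13 | 1-bromo-2-iodo-3,5-bis(triisopropylsilyloxy)benzene | CC(C)[Si](Oc1cc(Br)c(I)c(O[Si](C(C)C)(C(C)C)C(C)C)c1)(C(C)C)C(C)C
F4 | step 13 | (2R)-1-[2-bromo-4,6-bis(triisopropylsilyloxy)phenyl]-3-(methoxymethoxy)-3-methylbutan-2-ol | COCOC(C)(C)[C@H](O)Cc1c(Br)cc(O[Si](C(C)C)(C(C)C)C(C)C)cc1O[Si](C(C)C)(C(C)C)C(C)C
F5 | step 13 | 2-[7-geranyl-6-(methoxymethoxy)benzofuran-2-yl]-4,4,5,5-tetramethyl-1,3,2-dioxaborolane | COCOc1ccc2cc(B3OC(C)(C)C(C)(C)O3)oc2c1C/C=C(\C)CCC=C(C)C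
F6 | step 13 | (2R)-1-{2-[7-geranyl-6-(methoxymethoxy)benzofuran-2-yl]-4,6-bis(triisopropylsilyloxy)phenyl}-3-(methoxymethoxy)-3-methylbutan-2-ol | CC(C)=CCC/C(C)=C/Cc1c(OCOC)ccc2cc(-c3cc(O[Si](C(C)C)(C(C)C)C(C)C)cc(O[Si](C(C)C)(C(C)C)C(C)C)c3C[C@H](C(C)(C)OCOC)O)oc12
F7 | step 3 | 2-[6-(methoxymethoxy)-2-(trimethylsilyl)benzofuran-7-yl]-4,4,5,5-tetramethyl-1,3,2-dioxaborolane | COCOc1ccc2cc([Si](C)(C)C)oc2c1B1OC(C)(C)C(C)(C)O1
F8 | step 14 | (2R)-1-{2,4-bis[(tert-butyldimethylsilyl)oxy]-6-[7-geranyl-6-(methoxymethoxy)benzofuran-2-yl]phenyl}-3-(methoxymethoxy)-3-methylbutan-2-ol | CC(C)=CCC/C(C)=C/Cc1c(OCOC)ccc2cc(-c3cc(O[Si](C)(C)C(C)(C)C)cc(O[Si](C)(C)C(C)(C)C)c3C[C@H](C(C)(C)OCOC)O)oc12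
F9 | step 14 | (2R)-1-{2,4-bis[(tert-butyldimethylsilyl)oxy]-6-[7-geranyl-6-(methoxymethoxy)benzofuran-2-yl]phenyl}-3-(methoxymethoxy)-3-methylbutan-2-yl methanesulfonate | CC(C)=CCC/C(C)=C/Cc1c(OCOC)ccc2cc(-c3cc(O[Si](C)(C)C(C)(C)C)cc(O[Si](C)(C)C(C)(C)C)c3C[C@H](C(C)(C)OCOC)OS(C)(=O)=O)oc12
F10 | step 15 | (2S)-4-[7-geranyl-6-(methoxymethoxy)benzofuran-2-yl]-2-[2-(methoxymethoxy)propan-2-yl]-2,3-dihydrobenzofuran-6-yl acetate | CC(C)=CCC/C(C)=C/Cc1c(OCOC)ccc2cc(-c3cc(OC(C)=O)cc4c3C[C@@H](C(C)(C)OCOC)O4)oc12
F11 | step 15 | (2S)-4-(7-geranyl-6-hydroxybenzofuran-2-yl)-2-(2-hydroxypropan-2-yl)-2,3-dihydrobenzofuran-6-yl acetate | CC(C)=CCC/C(C)=C/Cc1c(O)ccc2cc(-c3cc(OC(C)=O)cc4c3C[C@@H](C(C)(C)O)O4)oc12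
A1 | alternative 1 | tert-butyl (2S)-4-bromo-6-(triisopropylsilyloxy)-2,3-dihydrobenzofuran-2-carboxylate | Brc1cc(O[Si](C(C)C)(C(C)C)C(C)C)cc2c1C[C@@H](C(=O)OC(C)(C)C)O2
A2 | alternative 2 | (2R)-1-{2-[7-geranyl-6-(methoxymethoxy)benzofuran-2-yl]-4,6-bis(triisopropylsilyloxy)phenyl}-3-(methoxymethoxy)-3-methylbutan-2-ol | CC(C)=CCC/C(C)=C/Cc1c(OCOC)ccc2cc(-c3cc(O[Si](C(C)C)(C(C)C)C(C)C)cc(O[Si](C(C)C)(C(C)C)C(C)C)c3C[C@H](C(C)(C)OCOC)O)oc12
A3 | alternative 2 | 1-bromo-2-iodo-3,5-bis(triisopropylsilyloxy)benzene | CC(C)[Si](Oc1cc(Br)c(I)c(O[Si](C(C)C)(C(C)C)C(C)C)c1)(C(C)C)C(C)C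
A4 | alternative 3 | tris-silyl ether of the target: triisopropyl{[(2S)-4-[7-geranyl-6-(triisopropylsilyloxy)benzofuran-2-yl]-2-[2-(triethylsilyloxy)propan-2-yl]-2,3-dihydrobenzofuran-6-yl]oxy}silane | CC(C)=CCC/C(C)=C/Cc1c(O[Si](C(C)C)(C(C)C)C(C)C)ccc2cc(-c3cc(O[Si](C(C)C)(C(C)C)C(C)C)cc4c3C[C@@H](C(C)(C)O[Si](CC)(CC)CC)O4)oc12
A5 | alternative 3 | 6-formyl-2-geranyl-3-(triisopropylsilyloxy)phenyl (2S)-2-[2-(triethylsilyloxy)propan-2-yl]-6-(triisopropylsilyloxy)-2,3-dihydrobenzofuran-4-carboxylate | O=Cc1ccc(O[Si](C(C)C)(C(C)C)C(C)C)c(C/C=C(\C)CCC=C(C)C)c1OC(=O)c1cc(O[Si](C(C)C)(C(C)C)C(C)C)cc2c1C[C@@H](C(C)(C)O[Si](CC)(CC)CC)O2
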